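A small charge of partner stands behind every percent of target. Saturated with gas, the solution in the flask holds, on the starting volume, partner worth 5.20% of the substrate charged, far less than the substrate itself; I called this the holding fraction. While the gas keeps refilling the partner, substrate meets a steady partner (pseudo-first-order), and percentages should not shift with the charge. If demand overtook the gas, control would change hands and the curve should sag.

| setting | Wednesday's | Tuesday's | Friday's | flask |
|---|---|---|---|---|
| substrate | 0.25 M (fed, over 10 min) | 0.25 M (fed, over 10 min) | 0.50 M (fed, over 10 min) | 0.25 M (fed, over 10 min) |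
| gas | 13 mM (held) | 13 mM (held) | 13 mM (held) | 13 mM (held) |
| catalyst | 0.11 mol% | 0.17 mol% | 0.22 mol% | 0.22 mol% |
| remark | run made earlier; the fed solution adds 1.0 times the starting volume | run made earlier; the fed solution adds 1.0 times the starting volume | run made earlier; the fed solution adds 1.0 times the starting volume | the fed solution adds 1.0 times the starting volume |
| time |  |  |  | 4.0 h |

| run | time / h | target / % |
|---|---|---|
| Wednesday's | 0.0833 | 7.4 |
| Wednesday's | 0.167 | 16.5 |
| Wednesday's | 0.333 | 28.4 |
| Wednesday's | 0.667 | 14.1 |
| Wednesday's | 1.33 | 3.3 |
| Wednesday's | 2.50 | 2.1 |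
| Tuesday's | 0.0833 | 5.8 |
| Tuesday's | 0.167 | 17.3 |
| Tuesday's | 0.333 | 28.8 |
| Tuesday's | 0.667 | 16.5 |
| Tuesday's | 1.33 | 3.7 |
| Tuesday's | 2.50 | 0.8 |
| Friday's | 0.0833 | 5.6 |
| Friday's | 0.200 | 19.2 |
| Friday's | 0.417 | 25.2 |
| Friday's | 1.00 | 9.2 |
| Friday's | 2.50 | 0.3 |

(each reading ± 1 percentage point)

- amounts are per litre of the starting volume; all of the dose is in the solution fed
- at the start none of partner is dissolved
- what was read earlier has a scatter of 1 percentage point, one standard deviation
- steps thought possible: substrate + partner <-> target; substrate + partner <-> isomer of the product; target + catalyst <-> isomer of the product + catalyst; gas <-> partner; target -> over-reaction product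
- percentages count the whole charge, also what has not yet gone in

* the best time, 4.0 h at the latest, for target
* the amount of target, in percent of the substrate charged, at that time

Wednesday's and Tuesday's runs have the flask's holding fraction. Friday's run had half of it and still read 25.2% at 0.417 h, so I took the gas as keeping up in the flask. Was one number enough? Tuesday's catalyst loading was 1.55 times Wednesday's, yet at 0.333 h they read 28.4% and 28.8%, closer than the scatter. I therefore read the flask off those two runs: about 28.6% near 0.333 h.

The forecast, made from the same runs, gave 28.8% at 0.34 h, on this ground: “Percent yield therefore seems largely independent of concentration and catalyst.”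

The flask gives 27.1% at 0.319 h.

    substrate + partner ⇌ target (K = 380 M⁻¹, k = 6.00 M⁻¹ min⁻¹)
    substrate + partner ⇌ isomer of the product (K = 170 M⁻¹, k = 1.70 M⁻¹ min⁻¹)
    target + catalyst ⇌ isomer of the product + catalyst, rate k3*[catalyst]*[target] forward; the back reaction follows from the equilibrium constant (k = 47.0 M⁻¹ min⁻¹)
    gas ⇌ partner, rate k4*(csat - [partner]) (kL = 2.30 min⁻¹)
    target → over-reaction product (k = 0.0780 min⁻¹)

In the flask, dissolved partner stood at 77.2% of its saturation level at 0.167 h and 88.7% at 0.319 h. At 4.00 h, the half-life of substrate by the forward step to target was 0.15 h, about that of target by over-reaction, 0.15 h.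

The neighbouring flask with 1.0 M of substrate has a holding fraction of 1.30%, a quarter of this flask's and below Friday's, so the runs no longer vouch for it. It gives 22.7%.

(The runs were computed for substances that don't exist; the scatter is artificial.)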